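Slowness was what struck me first in this flask: the starting material enters the productive line by a step whose forward half-life is 1.3 min, and the target lies further down that line.

in all of them: starting material 0.40 M; time 3.0 min

|  | protic impurity |
|---|---|
| summer | 0.400 M |
| dusk | 0.600 M |
| midnight | 1.00 M |

    starting material ⇌ intermediate A (K1 = 0.29, k1 = 0.0086 s⁻¹)
    intermediate A → intermediate B (k2 = 0.0019 s⁻¹)
    intermediate B → side product (k3 = 0.0044 s⁻¹)
    intermediate A ⇌ intermediate C (K4 = 0.94, k4 = 6.3 × 10⁻⁴ s⁻¹)
    intermediate B → target (k5 = 0.054 s⁻¹)
    intermediate C ⇌ intermediate D (K6 = 2.2, k6 = 0.0038 s⁻¹)
    starting material + protic impurity → quenched substrate (k7 = 0.20 L mol⁻¹ s⁻¹)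
    starting material ⇌ dormant form (K8 = 17, k8 = 0.0012 s⁻¹)
    target → over-reaction product (k9 = 0.030 s⁻¹)

- "hardly changes" means that all values lie within two and a half points (for a concentration: within two and a half percent of the largest)
- run time (summer): 3.0 min

1. [target] at the end for summer, dusk, midnight, in this order
2. how that number moves from the first to the last of them (falls, then rises / rises, then falls / hardly changes / falls all the way / rises all the way)

The starting material can also be quenched by the protic impurity, so I compared the two rates at one moment. I called the quench ratio the rate constant of the quench times c(protic impurity), divided by the forward rate constant of the first step: it tells how many times faster the starting material is quenched than it turns into intermediate A by the forward step, the way back not counted. At the start it was 9.30 in summer, so nearly all of what left by these two ways went to the quench at that moment.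

The bench rule says that a reagent in excess counts as constant, the pseudo-first-order treatment, and then the ratio scales with the charge. That gave 14.0 at the start of dusk and 23.3 at the start of midnight.

But the quench uses one impurity for each starting material, so I asked how the comparison drifts. The charge of impurity over the charge of starting material was 1.00 in summer, 1.50 in dusk and 2.50 in midnight. A full quench leaves 0.200 M of impurity in dusk, where the ratio is then 4.65, and 0.600 M in midnight, where it is 14.0. In summer the two charges match, so the rule fails there: the ratio sinks as the quench proceeds.

My reckoning went as far as the direction: with the charge of starting material held at 0.40 M, each step up in impurity raises the ratio, so I expected the target to fall all the way. I committed to no size, because the target's half-life by over-reaction, 0.39 min, is short against the run of 3.0 min, so the end value reflects what was formed late.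

The forecast gave 6.800 × 10⁻⁴ M, 2.000 × 10⁻⁴ M and 6.000 × 10⁻⁵ M, a shape that falls all the way, holding that “the target falls steeply as the impurity goes from matching the substrate to exceeding it”. It shared my direction and added sizes that I had not reckoned.

The flask gave 6.04 × 10⁻⁴ M, 1.71 × 10⁻⁴ M and 5.72 × 10⁻⁵ M, and the row falls all the way. In summer, 11% of the impurity and 4.15% of the starting material were left at 3.00 min. The quench ratio in summer had therefore sunk from 9.30 to 0.998, so the two forward rates were about level at that moment. In midnight, 60% of the impurity was left at 3.00 min, which puts the ratio at that moment at 14.1.

The constants used here are those of an exercise; what happens was integrated by code.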